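**Retrosynthetic overview**
1. The target is 7-methoxyflavone (rings A, C, B) carrying at C8 a butenolide ring D [O1', C2'(=O), C3' (on C8), C4'H, C5'(CH3)2]; only ring D has to be built.
2. Ring D is cut at C3'=C4' and at O1'–C5', giving a (7-methoxyflavon-8-yl)acetic acid unit (C8–CH2–CO2) and isobutyraldehyde (C4' is its CHO carbon, C5' its only α-carbon).
3. Enabling feature: C5' is a quaternary carbon holding two methyls and O1' next to the C4' methine, i.e. an α-oxygenated isobutyraldehyde that cannot enolise, and C3' lies between ring A and C2'=O, so it is a doubly activated CH2 in the open ester. The carboxyl oxygen is made electrophilic through a temporary N–O tether (N-methylhydroxylamine); an N-acyloxy enamine [3,3] shift turns it into the O1'–C5' bond, and an intramolecular aldol condensation then closes C3'=C4' and releases the tether as methylamine.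
4. The acetic acid chain comes from an allyl group placed at C8 by aromatic Claisen rearrangement of 7-(allyloxy)flavone, then O-methylation and oxidative cleavage.
5. Ring order: rings A, C and B are bought intact as 7-hydroxyflavone; ring D is formed last, in step 8.

Key step: step 8

Remark on the chemistry: the target has no stereocentre, and its ring C=C geometry is fixed by the five-membered ring. 7-Hydroxyflavone, allyl bromide, tert-butyl N-hydroxy-N-methylcarbamate and isobutyraldehyde are taken as purchasable.

**Step 1**
Reactants: 1 7-hydroxyflavone; 2 allyl bromide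
Product: 3 7-(allyloxy)flavone
Conditions: K2CO3, acetone, reflux
Reagents that add atoms: none
Why: Williamson ether synthesis; the phenoxide of 1 should displace the allylic bromide cleanly, and the flavone core has no other nucleophilic site.

**Step 2**
Reactants: 3 7-(allyloxy)flavone
Product: 4 8-allyl-7-hydroxyflavone
Conditions: PhNEt2, 200 °C
Reagents that add atoms: none
Why: Aromatic Claisen rearrangement ([3,3]-sigmatropic shift, then tautomerisation to the phenol); the C7–C8 bond of the chromone has the higher double-bond character, so the allyl group should migrate to C8 and not to C6, as with 7-allyloxy-chromones and -coumarins.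

**Step 3**
Reactants: 4 8-allyl-7-hydroxyflavone
Product: 5 8-allyl-7-methoxyflavone
Conditions: MeI, K2CO3, acetone, reflux
Reagents that add atoms: methyl iodide, CI
Why: Williamson O-methylation of the only acidic OH; it installs the 7-methoxy group of the target.

**Step 4**
Reactants: 5 8-allyl-7-methoxyflavone
Product: 6 (7-methoxy-4-oxo-2-phenyl-4H-chromen-8-yl)acetaldehyde
Conditions: OsO4 (cat.), NaIO4, 2,6-lutidine, dioxane/H2O, rt
Reagents that add atoms: osmium tetroxide, O=[Os](=O)(=O)=O (catalytic oxygen carrier); sodium periodate, [Na+].[O-]I(=O)(=O)=O (terminal oxidant that refills it)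
Why: Lemieux–Johnson oxidation (dihydroxylation, then glycol cleavage); the terminal monosubstituted alkene should react far faster with OsO4 than the conjugated, electron-poor C2=C3 bond of the pyranone ring.

**Step 5**
Reactants: 6 (7-methoxy-4-oxo-2-phenyl-4H-chromen-8-yl)acetaldehyde
Product: 7 (7-methoxy-4-oxo-2-phenyl-4H-chromen-8-yl)acetic acid
Conditions: NaClO2, NaH2PO4, 2-methyl-2-butene, t-BuOH/H2O, rt
Reagents that add atoms: sodium chlorite, [Na+].[O-]Cl=O
Why: Pinnick oxidation; chlorous acid oxidises only the aldehyde, and the alkene scavenger removes HOCl before it can chlorinate the methoxy-substituted ring A.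

**Step 6**
Reactants: 7 (7-methoxy-4-oxo-2-phenyl-4H-chromen-8-yl)acetic acid; 8 tert-butyl N-hydroxy-N-methylcarbamate
Product: 9 tert-butyl N-methyl-N-{[(7-methoxy-4-oxo-2-phenyl-4H-chromen-8-yl)acetyl]oxy}carbamate
Conditions: DCC, DMAP (cat.), CH2Cl2, 0 °C to rt
Reagents that add atoms: none
Why: Steglich-type carbodiimide coupling; the nitrogen of 8 is blocked by the Boc group, so only the acidic N–OH oxygen is acylated, which sets up the N–O tether.

**Step 7**
Reactants: 9 tert-butyl N-methyl-N-{[(7-methoxy-4-oxo-2-phenyl-4H-chromen-8-yl)acetyl]oxy}carbamate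
Product: 10 N-methyl-O-[(7-methoxy-4-oxo-2-phenyl-4H-chromen-8-yl)acetyl]hydroxylammonium chloride
Conditions: HCl (4 M in dioxane), 0 °C to rt
Reagents that add atoms: hydrogen chloride, Cl
Why: Acidolysis of the Boc carbamate (loss of 2-methylpropene and CO2); the nitrogen stays protonated as the salt, which should block O-to-N acyl migration, and anhydrous acid leaves the O-acyl bond and the aryl methyl ether intact.

**Step 8**
Reactants: 10 N-methyl-O-[(7-methoxy-4-oxo-2-phenyl-4H-chromen-8-yl)acetyl]hydroxylammonium chloride; 11 isobutyraldehyde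
Product: 16 3-(7-methoxy-4-oxo-2-phenyl-4H-chromen-8-yl)-5,5-dimethylfuran-2(5H)-one (target), via N-acyloxy enamine 12 (not isolated), via acyloxy imine 13 (not isolated), via acyloxy aldehyde 14 (not isolated), via aldol lactone 15 (not isolated)
Conditions: DMSO, rt; then DBU, 50 °C (same flask)
Reagents that add atoms: none
Why: Condensation of the N–H of 10 with 11 gives an N-acyloxy iminium ion that tautomerises to enamine 12, whose [3,3]-sigmatropic shift through a six-membered chair-like transition state breaks the weak N–O bond and joins the acyl carbonyl oxygen to the enamine β-carbon (the O1'–C5' bond), and the water of condensation hydrolyses imine 13 to aldehyde 14; DBU then enolises the ArCH2 group, which adds to the aldehyde carbon and loses water by E1cB to set the C3'=C4' double bond. The closest known reaction types are the α-acyloxylation of aldehydes, α-branched ones included, with N-methyl-O-acylhydroxylamine hydrochlorides, and the base-mediated cyclodehydration of arylacetic esters of α-hydroxy carbonyl compounds to 3-aryl-2(5H)-furanones (intramolecular Knoevenagel-type aldol condensation). Ring D closes in a 5-(enolexo)-exo-trig mode. The two stereocentres of 15 are transient and are erased by the dehydration, and the target has none. The step needs oxygenation at one defined carbon and enolisation at one defined carbon: 11 has a single α-carbon with a single hydrogen, so only one enamine can form and 14 can neither enolise nor be oxygenated again, and the only acidic C–H left is the CH2 between ring A and the ester carbonyl. The quaternary C5' also means that the product cannot isomerise out of conjugation under the base.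

**Compound list**
1 | 7-hydroxyflavone (7-hydroxy-2-phenyl-4H-chromen-4-one) | Oc1ccc2c(=O)cc(-c3ccccc3)oc2c1 | starting material
2 | allyl bromide (3-bromoprop-1-ene) | C=CCBr | starting material
3 | 7-(allyloxy)flavone | C=CCOc1ccc2c(=O)cc(-c3ccccc3)oc2c1 | intermediate
4 | 8-allyl-7-hydroxyflavone | Oc1ccc2c(=O)cc(-c3ccccc3)oc2c1CC=C | intermediate
5 | 8-allyl-7-methoxyflavone | COc1ccc2c(=O)cc(-c3ccccc3)oc2c1CC=C | intermediate
6 | (7-methoxy-4-oxo-2-phenyl-4H-chromen-8-yl)acetaldehyde | COc1ccc2c(=O)cc(-c3ccccc3)oc2c1CC=O | intermediate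
7 | (7-methoxy-4-oxo-2-phenyl-4H-chromen-8-yl)acetic acid | COc1ccc2c(=O)cc(-c3ccccc3)oc2c1CC(=O)O | intermediate
8 | tert-butyl N-hydroxy-N-methylcarbamate | CN(O)C(=O)OC(C)(C)C | starting material
9 | tert-butyl N-methyl-N-{[(7-methoxy-4-oxo-2-phenyl-4H-chromen-8-yl)acetyl]oxy}carbamate | COc1ccc2c(=O)cc(-c3ccccc3)oc2c1CC(=O)ON(C)C(=O)OC(C)(C)C | intermediate
10 | N-methyl-O-[(7-methoxy-4-oxo-2-phenyl-4H-chromen-8-yl)acetyl]hydroxylammonium chloride | COc1ccc2c(=O)cc(-c3ccccc3)oc2c1CC(=O)O[NH2+]C.[Cl-] | intermediate
11 | isobutyraldehyde (2-methylpropanal) | CC(C)C=O | starting material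
12 | N-acyloxy enamine: N-methyl-N-(2-methylprop-1-en-1-yl)-O-[(7-methoxy-4-oxo-2-phenyl-4H-chromen-8-yl)acetyl]hydroxylamine | COc1ccc2c(=O)cc(-c3ccccc3)oc2c1CC(=O)ON(C)C=C(C)C | intermediate
13 | acyloxy imine: (E)-2-methyl-1-(methylimino)propan-2-yl (7-methoxy-4-oxo-2-phenyl-4H-chromen-8-yl)acetate | COc1ccc2c(=O)cc(-c3ccccc3)oc2c1CC(=O)OC(C)(C)/C=N/C | intermediate
14 | acyloxy aldehyde: 2-methyl-1-oxopropan-2-yl (7-methoxy-4-oxo-2-phenyl-4H-chromen-8-yl)acetate | COc1ccc2c(=O)cc(-c3ccccc3)oc2c1CC(=O)OC(C)(C)C=O | intermediate
15 | aldol lactone: 4-hydroxy-3-(7-methoxy-4-oxo-2-phenyl-4H-chromen-8-yl)-5,5-dimethyldihydrofuran-2(3H)-one (racemic, mixture of diastereomers) | COc1ccc2c(=O)cc(-c3ccccc3)oc2c1C1C(O)C(C)(C)OC1=O | intermediate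
16 | 3-(7-methoxy-4-oxo-2-phenyl-4H-chromen-8-yl)-5,5-dimethylfuran-2(5H)-one (CNP0102581.0, achiral) | COc1ccc2c(=O)cc(-c3ccccc3)oc2c1C1=CC(C)(C)OC1=O | target

**Step count and risks**
Total step count: 8. Longest linear sequence: 8 steps (1 to 16; compounds 2, 8 and 11 are purchased).

Steps most likely to fail:

1. Step 8 (key step). O-to-N acyl migration of the reagent may outrun enamine formation, the aldol lactone may resist dehydration, or the tertiary ester may be cleaved by DBU or by the released methylamine before ring closure. The fallback sets out from acid 7 and comes back at target 16, and makes the same two ring bonds by enolate alkylation, cationic lactonisation and dehydrogenation. Acid 7 is esterified with MeI and K2CO3 in DMF to methyl (7-methoxy-4-oxo-2-phenyl-4H-chromen-8-yl)acetate F1. The lithium enolate of F1 is formed with LiN(SiMe3)2 in THF at −78 °C and alkylated with 3-bromo-2-methylprop-1-ene to methyl 2-(7-methoxy-4-oxo-2-phenyl-4H-chromen-8-yl)-4-methylpent-4-enoate F2. Aqueous H2SO4/AcOH at 60 °C should protonate the 1,1-disubstituted alkene of F2 so that the ester carbonyl oxygen captures the tertiary cation and methanol is lost, giving 3-(7-methoxy-4-oxo-2-phenyl-4H-chromen-8-yl)-5,5-dimethyldihydrofuran-2(3H)-one F3. α-Selenenylation of F3 with LiN(SiMe3)2 and PhSeCl in THF at −78 °C gives 3-(7-methoxy-4-oxo-2-phenyl-4H-chromen-8-yl)-5,5-dimethyl-3-(phenylselanyl)dihydrofuran-2(3H)-one F4. Oxidation of F4 with H2O2/pyridine in CH2Cl2 at 0 °C should trigger selenoxide syn-elimination, which can only take a C4' hydrogen, and give 16.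

2. Step 7. When the Boc group is removed and the salt is handled, the activated acyl group may be lost by acidolysis or may migrate from O to N. The fallback sets out from acid 7 and aldehyde 11 and comes back at enamine 12 inside step 8; it moves the N–O unit onto the aldehyde partner. Acid 7 is converted with oxalyl chloride and catalytic DMF in CH2Cl2 into (7-methoxy-4-oxo-2-phenyl-4H-chromen-8-yl)acetyl chloride F5. Aldehyde 11 is condensed with purchased N-methylhydroxylamine hydrochloride (NaHCO3, MgSO4, CH2Cl2) to (Z)-N,2-dimethylpropan-1-imine N-oxide F6. Acid chloride F5 should O-acylate nitrone F6 at −78 °C, and Et3N then deprotonates the N-acyloxy iminium ion to enamine 12. This rearranges to 13, aqueous work-up gives 14, and DBU closes ring D to 16 as in step 8 (acylation–rearrangement of aldonitrones).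

3. Step 2. The allyl group may migrate in part to C6, or the flavone may decompose at about 200 °C. The fallback sets out from allyl bromide 2 and purchased paeonol (1-(2-hydroxy-4-methoxyphenyl)ethanone, CC(=O)c1ccc(OC)cc1O) and comes back at 5; it builds the pyranone ring after the allyl group is in place, so the regiochemistry is not in question. O-Allylation of paeonol with 2 (K2CO3, DMF, 60 °C) gives 1-[2-(allyloxy)-4-methoxyphenyl]ethanone F7. Claisen rearrangement of F7 in PhNEt2 at 200 °C can only reach the single free ortho position and gives 1-(3-allyl-2-hydroxy-4-methoxyphenyl)ethanone F8. Benzoylation of F8 with PhCOCl in pyridine gives 2-acetyl-6-allyl-5-methoxyphenyl benzoate F9. Baker–Venkataraman rearrangement of F9 with KOH in pyridine at 50 °C gives 1-(3-allyl-2-hydroxy-4-methoxyphenyl)-3-phenylpropane-1,3-dione F10. Cyclodehydration of F10 with TsOH in toluene at reflux then gives 8-allyl-7-methoxyflavone 5.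

**Further compounds**
F1 | step 8 | methyl (7-methoxy-4-oxo-2-phenyl-4H-chromen-8-yl)acetate | COc1ccc2c(=O)cc(-c3ccccc3)oc2c1CC(=O)OC
F2 | step 8 | methyl 2-(7-methoxy-4-oxo-2-phenyl-4H-chromen-8-yl)-4-methylpent-4-enoate (racemic) | COc1ccc2c(=O)cc(-c3ccccc3)oc2c1C(CC(C)=C)C(=O)OC
F3 | step 8 | 3-(7-methoxy-4-oxo-2-phenyl-4H-chromen-8-yl)-5,5-dimethyldihydrofuran-2(3H)-one (racemic) | COc1ccc2c(=O)cc(-c3ccccc3)oc2c1C1CC(C)(C)OC1=O
F4 | step 8 | 3-(7-methoxy-4-oxo-2-phenyl-4H-chromen-8-yl)-5,5-dimethyl-3-(phenylselanyl)dihydrofuran-2(3H)-one (racemic) | COc1ccc2c(=O)cc(-c3ccccc3)oc2c1C1([Se]c3ccccc3)CC(C)(C)OC1=O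
F5 | step 7 | (7-methoxy-4-oxo-2-phenyl-4H-chromen-8-yl)acetyl chloride | COc1ccc2c(=O)cc(-c3ccccc3)oc2c1CC(=O)Cl
F6 | step 7 | (Z)-N,2-dimethylpropan-1-imine N-oxide | CC(C)/C=[N+](\[O-])C
F7 | step 2 | 1-[2-(allyloxy)-4-methoxyphenyl]ethanone | CC(=O)c1ccc(OC)cc1OCC=C
F8 | step 2 | 1-(3-allyl-2-hydroxy-4-methoxyphenyl)ethanone | CC(=O)c1ccc(OC)c(CC=C)c1O
F9 | step 2 | 2-acetyl-6-allyl-5-methoxyphenyl benzoate | CC(=O)c1ccc(OC)c(CC=C)c1OC(=O)c1ccccc1
F10 | step 2 | 1-(3-allyl-2-hydroxy-4-methoxyphenyl)-3-phenylpropane-1,3-dione | O=C(CC(=O)c1ccccc1)c1ccc(OC)c(CC=C)c1O
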